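**Strategy.** Lignan numbering is used: oxolane ring O–C7(aryl)–C8(C9H2OH)–C8'(C7'H(OH)Ar')–C9'H2. The aryl–C7 bond is the last skeletal bond made. Because the C9 and C7' substituents are cis on the oxolane, O7' and C9 can be tied as a γ-lactone, giving a cis-fused 3,7-dioxabicyclo[3.3.0]octan-2-one whose acetal carbon is C7. Its bicyclic oxocarbenium ion takes the guaiacyl group from a potassium aryltrifluoroborate on the convex face, forming the aryl–C7 bond and the C7 stereocentre (trans to the C8 substituent) in one operation. The precursor is a lactone-fused 2-methoxyoxolane from an Evans aldol–lactonisation; lactone reduction later frees the C9 and C7' hydroxyls.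

Key step: step 6

Remark on the target: the SMILES corresponds to the (7S,8R,7'S,8'R) isomer, with aryl/CH2OH trans (C7/C8) and CH2OH/carbinol side chain cis (C8/C8') on the oxolane.

Remark on compound 9: it is carried as the mixture of epimers at its acetal carbon (C7), since both ionise to the same oxocarbenium ion; its SMILES leaves that centre open.

Remark on ring numbering: in the bicyclic names, C1 = C8, C2 = C9, O3 = O7', C4 = C7', C5 = C8', C6 = C9', C8 = C7 of the lignan numbering.

Step 1
Reactants: 1 (S)-4-benzyloxazolidin-2-one; 2 methyl 4-chloro-4-oxobutanoate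
Product: 3 (S)-4-benzyl-3-(4-methoxy-4-oxobutanoyl)oxazolidin-2-one
Conditions: n-BuLi, THF, −78 °C; then 2, −78 to 0 °C
Reagents that add atoms: none
Why: N-acylation of the lithiated oxazolidinone by the acid chloride is much faster than attack at the methyl ester, which should give the Evans imide cleanly.

Step 2
Reactants: 3 (S)-4-benzyl-3-(4-methoxy-4-oxobutanoyl)oxazolidin-2-one; 4 4-(benzyloxy)-3-methoxybenzaldehyde
Product: 6 (4S)-4-benzyl-3-{[(2S,3S)-2-(4-benzyloxy-3-methoxyphenyl)-5-oxooxolan-3-yl]carbonyl}oxazolidin-2-one (trans lactone), via syn-aldol adduct 5 (not isolated)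
Conditions: Bu2BOTf, iPr2NEt, CH2Cl2, −78 to 0 °C; 4, −78 to 0 °C; pH 7 buffer, MeOH, H2O2, 0 °C; then CSA (cat.), CH2Cl2, rt
Reagents that add atoms: none
Why: In this Evans syn-aldol reaction the Z boron enolate should react through a chair Zimmerman–Traxler transition state on the face away from the benzyl group of the (S)-auxiliary, setting C8' and C7' (syn), after which the C7' hydroxyl closes the γ-lactone on the methyl ester to give the trans-disubstituted lactone.

Step 3
Reactants: 6 (4S)-4-benzyl-3-{[(2S,3S)-2-(4-benzyloxy-3-methoxyphenyl)-5-oxooxolan-3-yl]carbonyl}oxazolidin-2-one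
Product: 7 (4R,5S)-5-(4-benzyloxy-3-methoxyphenyl)-4-(hydroxymethyl)oxolan-2-one
Conditions: NaBH4, THF/H2O (4:1), 0 °C to rt
Reagents that add atoms: none
Why: Reductive cleavage of the N-acyloxazolidinone with NaBH4 in wet THF should reduce the activated exocyclic imide carbonyl (C9') to the primary alcohol and leave the less electrophilic γ-lactone and both stereocentres untouched.

Step 4
Reactants: 7 (4R,5S)-5-(4-benzyloxy-3-methoxyphenyl)-4-(hydroxymethyl)oxolan-2-one
Product: 9 (1S,4S,5R)-4-(4-benzyloxy-3-methoxyphenyl)-8-methoxy-3,7-dioxabicyclo[3.3.0]octan-2-one (cis-fused; aryl exo; epimers at C8), via hydroxymethylidene lactone 8 (not isolated)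
Conditions: LDA (3.2 equiv), THF, −78 °C (7 added to the base); HCO2Et, −78 to 0 °C; 1 M HCl; then CSA (cat.), MeOH, 3 Å MS, rt
Reagents that add atoms: ethyl formate CCOC=O; methanol CO
Why: Crossed Claisen formylation of the lactone enolate (as the alkoxide–enolate dianion, whose carbonyl cannot be attacked by the alkoxide) should install C7, and acid-catalysed addition of the C9' hydroxyl to the formyl carbon with methanol exchange then gives the mixed cyclic acetal, in which C8, epimerisable through the enol, can only settle in the cis ring fusion.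

Step 5
Reactants: 10 [4-(benzyloxy)-3-methoxyphenyl]boronic acid
Product: 11 potassium [4-(benzyloxy)-3-methoxyphenyl]trifluoroborate
Conditions: KHF2, MeOH/H2O, rt
Reagents that add atoms: potassium hydrogen difluoride [K+].[F-].F
Why: Treatment of an arylboronic acid with KHF2 is the standard route to the crystalline potassium aryltrifluoroborate.

Step 6
Reactants: 9 (1S,4S,5R)-4-(4-benzyloxy-3-methoxyphenyl)-8-methoxy-3,7-dioxabicyclo[3.3.0]octan-2-one; 11 potassium [4-(benzyloxy)-3-methoxyphenyl]trifluoroborate
Product: 14 (1S,4S,5R,8S)-4,8-bis(4-benzyloxy-3-methoxyphenyl)-3,7-dioxabicyclo[3.3.0]octan-2-one (both aryl groups exo), via aryldifluoroborane 12 (not isolated), via oxocarbenium ion 13 (not isolated)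
Conditions: BF3·OEt2 (3 equiv), 11 (2 equiv), CH2Cl2/MeCN, −40 to 0 °C; aq. NaHCO3
Reagents that add atoms: none
Why: BF3·OEt2 abstracts fluoride from 11 to give the Lewis-acidic aryldifluoroborane 12, which ionises the exocyclic C7–OMe bond of 9 to the bicyclic oxocarbenium ion 13, and the aryl group then passes from the aryl(methoxy)difluoroborate to C7 by ipso substitution, so the position on the arene is fixed by the C–B bond (para to the benzyloxy group) and no ring is closed. The closest known reaction type is the BF3-promoted coupling of potassium organotrifluoroborates with mixed O,O-acetals, together with the C-arylation of furanosyl oxocarbenium ions. The new C7 stereocentre is controlled by the cis-fused 3,7-dioxabicyclo[3.3.0]octane: the aryl group should enter on the convex face, anti to the C8–C9 bond, which gives the exo (7,8-trans) isomer. This isomer is also the more stable one, and an endo product could equilibrate to it through reversible benzylic C7–O ionisation under the Lewis acid. The step needs substitution to outrun loss of the C8 proton to the conjugated enol ether, which is disfavoured because the double bond would sit at the ring fusion and because the reaction is run cold with excess borate. The benzylic C7'–O bond should stay closed since its leaving group is a carboxylate held in the lactone ring.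

Step 7
Reactants: 14 (1S,4S,5R,8S)-4,8-bis(4-benzyloxy-3-methoxyphenyl)-3,7-dioxabicyclo[3.3.0]octan-2-one
Product: 15 (S)-(4-benzyloxy-3-methoxyphenyl)[(3R,4R,5S)-5-(4-benzyloxy-3-methoxyphenyl)-4-(hydroxymethyl)oxolan-3-yl]methanol
Conditions: LiAlH4, THF, 0 °C; then H2O, aq. NaOH
Reagents that add atoms: none
Why: LiAlH4 reduction of the γ-lactone to the 1,4-diol should release the C9 primary hydroxyl and the C7' benzylic hydroxyl at once without touching any stereocentre.

Step 8
Reactants: 15 4,4'-di-O-benzyl derivative of the target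
Product: 16 (S)-(4-hydroxy-3-methoxyphenyl)[(3R,4R,5S)-5-(4-hydroxy-3-methoxyphenyl)-4-(hydroxymethyl)oxolan-3-yl]methanol
Conditions: H2 (1 atm), Pd/C, NaHCO3, EtOAc, rt, stopped at full debenzylation
Reagents that add atoms: none
Why: Catalytic hydrogenolysis should cleave the two aryl benzyl ethers far faster than the secondary benzylic alcohol or the 2-aryloxolane C–O bond in neutral buffered ethyl acetate, as is usual for 4-O-benzyl guaiacyl carbinols, so a monitored reaction should give the free bisphenol.

**Compound list**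

1 | (S)-4-benzyloxazolidin-2-one | O=C1OC[C@H](Cc2ccccc2)N1 | starting material
2 | methyl 4-chloro-4-oxobutanoate | COC(=O)CCC(Cl)=O | starting material
3 | (S)-4-benzyl-3-(4-methoxy-4-oxobutanoyl)oxazolidin-2-one | COC(=O)CCC(=O)N1C(=O)OC[C@@H]1Cc1ccccc1 | intermediate
4 | 4-(benzyloxy)-3-methoxybenzaldehyde | O=Cc1ccc(OCc2ccccc2)c(OC)c1 | starting material
5 | methyl (3S)-3-{(S)-[4-(benzyloxy)-3-methoxyphenyl](hydroxy)methyl}-4-[(4S)-4-benzyl-2-oxooxazolidin-3-yl]-4-oxobutanoate (syn-aldol adduct) | COC(=O)C[C@@H]([C@H](O)c1ccc(OCc2ccccc2)c(OC)c1)C(=O)N1C(=O)OC[C@@H]1Cc1ccccc1 | intermediate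
6 | (4S)-4-benzyl-3-{[(2S,3S)-2-(4-benzyloxy-3-methoxyphenyl)-5-oxooxolan-3-yl]carbonyl}oxazolidin-2-one | COc1cc(ccc1OCc1ccccc1)[C@H]1OC(=O)C[C@@H]1C(=O)N1C(=O)OC[C@@H]1Cc1ccccc1 | intermediate
7 | (4R,5S)-5-(4-benzyloxy-3-methoxyphenyl)-4-(hydroxymethyl)oxolan-2-one | COc1cc(ccc1OCc1ccccc1)[C@H]1OC(=O)C[C@@H]1CO | intermediate
8 | (4R,5S)-5-(4-benzyloxy-3-methoxyphenyl)-3-(hydroxymethylidene)-4-(hydroxymethyl)oxolan-2-one | COc1cc(ccc1OCc1ccccc1)[C@H]1OC(=O)C(=CO)[C@@H]1CO | intermediate
9 | (1S,4S,5R)-4-(4-benzyloxy-3-methoxyphenyl)-8-methoxy-3,7-dioxabicyclo[3.3.0]octan-2-one (epimers at the acetal carbon) | COc1cc(ccc1OCc1ccccc1)[C@H]1OC(=O)[C@@H]2C(OC)OC[C@H]12 | intermediate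
10 | [4-(benzyloxy)-3-methoxyphenyl]boronic acid | OB(O)c1ccc(OCc2ccccc2)c(OC)c1 | starting material
11 | potassium [4-(benzyloxy)-3-methoxyphenyl]trifluoroborate | [K+].F[B-](F)(F)c1ccc(OCc2ccccc2)c(OC)c1 | intermediate
12 | [4-(benzyloxy)-3-methoxyphenyl]difluoroborane | FB(F)c1ccc(OCc2ccccc2)c(OC)c1 | intermediate
13 | (1S,4S,5R)-4-(4-benzyloxy-3-methoxyphenyl)-2-oxo-3-oxa-7-oxoniabicyclo[3.3.0]oct-7-ene (oxocarbenium ion) | COc1cc(ccc1OCc1ccccc1)[C@H]1OC(=O)[C@@H]2C=[O+]C[C@H]12 | intermediate
14 | (1S,4S,5R,8S)-4,8-bis(4-benzyloxy-3-methoxyphenyl)-3,7-dioxabicyclo[3.3.0]octan-2-one | COc1cc(ccc1OCc1ccccc1)[C@H]1OC(=O)[C@@H]2[C@@H](c3ccc(OCc4ccccc4)c(OC)c3)OC[C@H]12 | intermediate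
15 | (S)-(4-benzyloxy-3-methoxyphenyl)[(3R,4R,5S)-5-(4-benzyloxy-3-methoxyphenyl)-4-(hydroxymethyl)oxolan-3-yl]methanol | COc1cc(ccc1OCc1ccccc1)[C@@H](O)[C@H]1CO[C@H](c2ccc(OCc3ccccc3)c(OC)c2)[C@H]1CO | intermediate
16 | (S)-(4-hydroxy-3-methoxyphenyl)[(3R,4R,5S)-5-(4-hydroxy-3-methoxyphenyl)-4-(hydroxymethyl)oxolan-3-yl]methanol | COc1cc([C@@H](O)[C@H]2CO[C@H](c3ccc(O)c(OC)c3)[C@H]2CO)ccc1O | target

**Step count.** Total: 8 steps. Longest linear sequence: 7 steps (steps 1–4 and 6–8, from 1 to 16); step 5 prepares the aryl donor.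

**Steps most likely to fail**

1. Step 6 (key step). The oxocarbenium ion may lose its C8 proton (elimination to the conjugated enol ether), the electron-rich borate may protodeboronate, or the lactone may open at the benzylic C7'–O bond before aryl transfer. The fallback sets out from 9 and removes the lactone first, so that neither an acidic hydrogen next to the cation nor a benzylic acyloxy group is present. Reduction of 9 with LiAlH4 (THF, 0 °C) should give the diol acetal F1. Silylation (TBSCl, imidazole, DMF) gives the bis(tert-butyldimethylsilyl) ether F2. The monocyclic 2-methoxyoxolane is then arylated with 11 and BF3·OEt2 (CH2Cl2/MeCN, −78 °C) to the silylated diaryloxolane F3. Here the 7,8-trans isomer is expected from attack anti to the C8 substituent and from acid equilibration of the benzylic C7 centre. TBAF (THF) then gives 15, where the route is rejoined; steps 6 and 7 are replaced.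

2. Step 4. The alkoxide may attack the lactone carbonyl before enolisation (migration of the lactone from O7' to O9'), formylation may stop at oxygen, or the formyl lactone may rest as its enol instead of closing to the acetal. The fallback sets out from 7 and avoids enolate chemistry. Heating 7 with tert-butoxybis(dimethylamino)methane (toluene, 80 °C) should give the dimethylaminomethylidene lactone F4. Treatment with HCl (1.2 equiv) in MeOH then hydrolyses the enamine and closes the C9' hydroxyl onto C7, returning to the route at 9.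

3. Step 3. Borohydride may also attack the lactone, or the basic aqueous medium may induce lactone migration to the new primary hydroxyl. The fallback sets out from 6 and separates cleavage from reduction. LiOH/H2O2 (THF/H2O, 0 °C, then acidification) removes the auxiliary to give the paraconic acid F5. BH3·SMe2 (THF, 0 °C) then reduces the carboxylic acid selectively in the presence of the lactone under non-basic conditions, returning to the route at 7.

**Further compounds**

F1 | step 6 | (S)-(4-benzyloxy-3-methoxyphenyl)[(3R,4R)-4-(hydroxymethyl)-5-methoxyoxolan-3-yl]methanol (epimers at the acetal carbon) | COc1cc(ccc1OCc1ccccc1)[C@@H](O)[C@H]1COC(OC)[C@H]1CO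
F2 | step 6 | bis(tert-butyldimethylsilyl) ether of F1 | COc1cc(ccc1OCc1ccccc1)[C@@H](O[Si](C)(C)C(C)(C)C)[C@H]1COC(OC)[C@H]1CO[Si](C)(C)C(C)(C)C
F3 | step 6 | bis(tert-butyldimethylsilyl) ether of 15 | COc1cc(ccc1OCc1ccccc1)[C@@H](O[Si](C)(C)C(C)(C)C)[C@H]1CO[C@H](c2ccc(OCc3ccccc3)c(OC)c2)[C@H]1CO[Si](C)(C)C(C)(C)C
F4 | step 4 | (4R,5S)-5-(4-benzyloxy-3-methoxyphenyl)-3-[(dimethylamino)methylidene]-4-(hydroxymethyl)oxolan-2-one | COc1cc(ccc1OCc1ccccc1)[C@H]1OC(=O)C(=CN(C)C)[C@@H]1CO
F5 | step 3 | (2S,3S)-2-(4-benzyloxy-3-methoxyphenyl)-5-oxooxolane-3-carboxylic acid | COc1cc(ccc1OCc1ccccc1)[C@H]1OC(=O)C[C@@H]1C(O)=O
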